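Locants used throughout: C1 methyl-bearing fusion carbon, C2 and C3 ring CH2, C4 isopropyl carbinol, C5 fusion CH, C6 ester carbinol beside C5, C7 CH2, C8=C9 alkene (methyl on C8), C10 ester carbinol beside C1; five-membered ring C1–C5, seven-membered ring C1 and C5–C10.
Enabling feature: in the seven-membered ring an oxygenated carbon (C10) lies between C1 and C9 and a second oxygen sits on C6, so the ring is the (4+3) adduct of an oxyallyl unit C1–C10(O)–C9 and a 2-silyloxydiene C5=C6(O)–C7=C8; the C2–C4 chain joining C1 to C5 is the tether that becomes the five-membered ring.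
Cuts: both angelate C–O bonds, then C8=C9 (back to a C10 ketone), then C1–C5 and C8–C9 together to an open-chain chloromethyl ketone; that chain is cut at C5–C6 (dithiane anion plus epoxide) and at C2–C3 (radical addition to methyl methacrylate).
Forward: a C4 epoxy alcohol is extended first towards C10 and then towards C8, the silyloxydiene and the chloroketone are installed, both rings close in step 12, and the C6 and C10 oxygens are then set and acylated.
Stereochemistry: C4 from Sharpless epoxidation; C1 and C5 from the cycloaddition under control of C4; C6 from reduction directed by the C4 hydroxyl; C10 from hydride attack anti to the angular methyl followed by Mitsunobu inversion with angelic acid.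
Key step: step 12

Remark: from 7 to 19 the methyl-bearing carbon that becomes C1 is carried as both epimers (it turns trigonal in step 12); bicyclic compounds are named with the locants above on the bicyclo[5.3.0]decane skeleton, and CIP letters at C5 and C8 change between 21, 22 and 23 only because substituent priorities change.

Step 1
Reactants: 1 prop-2-yn-1-ol; 2 isopropylmagnesium chloride
Product: 3 3-methyl-2-methylidenebutan-1-ol
Conditions: 2 (2.3 equiv), CuI (10 mol%), THF, 0 °C to rt; aq NH4Cl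
Reagents that add atoms: none
Why: Copper-catalysed anti-carbomagnesiation of the propargylic alkoxide puts the isopropyl group on the internal alkyne carbon through a chelated vinylmagnesium species, giving the 2-substituted allylic alcohol on protonation.

Step 2
Reactants: 3
Product: 4 [(2R)-2-(propan-2-yl)oxiran-2-yl]methanol
Conditions: Ti(OiPr)4 (10 mol%), D-(−)-diisopropyl tartrate (12 mol%), t-BuOOH, 4 Å MS, CH2Cl2, −20 °C
Reagents that add atoms: tert-butyl hydroperoxide, CC(C)(C)OO
Why: Sharpless asymmetric epoxidation of a 2-substituted allylic alcohol, in which D-(−)-tartrate should give the R epoxide (L-(+)-tartrate gives the S series with 2-alkyl allyl alcohols), and this sets C4.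

Step 3
Reactants: 4
Product: 5 (2R)-2-(iodomethyl)-3-methylbutane-1,2-diol
Conditions: LiI, AcOH, THF, rt
Reagents that add atoms: lithium iodide, [Li+].[I-]
Why: Acid-assisted SN2 opening of the epoxide by iodide (halohydrin formation) can only take place at the CH2 carbon, so the quaternary C–O bond and its configuration are untouched.

Step 4
Reactants: 5; 6 methyl methacrylate
Product: 7 methyl (5R)-5,6-dihydroxy-2-methyl-5-(propan-2-yl)hexanoate
Conditions: 6 (5 equiv), Bu3SnH (slow addition), AIBN (cat.), PhH, 80 °C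
Reagents that add atoms: none
Why: Giese radical conjugate addition, in which the primary radical from the C–I bond adds to the acrylate terminus and the alpha-ester radical takes hydrogen from the stannane, forms C2–C3 at a neopentyl-type carbon where ionic substitution would fail.

Step 5
Reactants: 7
Product: 9 methyl 2-methyl-4-[(2R)-2-(propan-2-yl)oxiran-2-yl]butanoate, via primary tosylate 8 (not isolated)
Conditions: TsCl, Et3N, Bu2SnO (cat.), CH2Cl2, 0 °C; then K2CO3, MeOH, rt
Reagents that add atoms: none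
Why: Selective sulfonylation of the primary hydroxyl and intramolecular Williamson closure (3-exo-tet) by the tertiary alkoxide rebuild the epoxide on the second arm without touching the C4–O bond.

Step 6
Reactants: 10 (E)-but-2-enal; 11 propane-1,3-dithiol
Product: 12 2-[(1E)-prop-1-en-1-yl]-1,3-dithiane
Conditions: BF3·OEt2, AcOH, CHCl3, 0 °C to rt
Reagents that add atoms: none
Why: Lewis-acid dithioacetalisation of the enal gives the Corey–Seebach acyl-anion precursor that carries C6, C7, C8 and the C8 methyl.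

Step 7
Reactants: 9; 12
Product: 15 (5S)-5-hydroxy-2-methyl-5-(propan-2-yl)-6-{2-[(1E)-prop-1-en-1-yl]-1,3-dithian-2-yl}hexanoic acid, via lithium epoxy-carboxylate 13 (not isolated), via 2-lithiodithiane 14 (not isolated)
Conditions: 9: LiOH, THF–H2O, rt, then dried (PhMe azeotrope); 12: n-BuLi, THF, −30 °C; 13 added to 14 (2.2 equiv), THF, −78 to 0 °C; 1 M HCl to pH 4
Reagents that add atoms: lithium hydroxide, [Li+].[OH-]
Why: Corey–Seebach umpolung, in which the dithiane anion opens the epoxide by SN2 at its CH2 carbon through the sulfur-bearing carbon, forms C5–C6 with C4 untouched, while prior saponification masks C10 as a carboxylate that is neither attacked nor enolised (an ester enolate would cyclise onto the epoxide).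

Step 8
Reactants: 15
Product: 16 (5S)-5-hydroxy-N-methoxy-N,2-dimethyl-5-(propan-2-yl)-6-{2-[(1E)-prop-1-en-1-yl]-1,3-dithian-2-yl}hexanamide
Conditions: MeNH(OMe)·HCl, EDC·HCl, HOBt, iPr2NEt, CH2Cl2, 0 °C to rt
Reagents that add atoms: N,O-dimethylhydroxylamine hydrochloride, CNOC.Cl
Why: Carbodiimide amide coupling gives the Weinreb amide, the hindered tertiary hydroxyl being a far poorer nucleophile for the active ester than the amine.

Step 9
Reactants: 16
Product: 17 (5S,8E)-5-hydroxy-N-methoxy-N,2-dimethyl-7-oxo-5-(propan-2-yl)dec-8-enamide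
Conditions: PhI(OCOCF3)2, NaHCO3, MeCN–H2O (9:1), 0 °C
Reagents that add atoms: water, O
Why: Oxidative dethioacetalisation (activation at sulfur, then hydrolysis) unmasks the C6 ketone as the E enone under buffered conditions that spare the aldol-type tertiary alcohol.

Step 10
Reactants: 17
Product: 18 (5R,6Z,8E)-N-methoxy-N,2-dimethyl-5-(propan-2-yl)-5,7-bis[(triethylsilyl)oxy]deca-6,8-dienamide
Conditions: Et3SiOTf (3.5 equiv), Et3N, CH2Cl2, −78 to 0 °C
Reagents that add atoms: triethylsilyl trifluoromethanesulfonate, CC[Si](CC)(CC)OS(=O)(=O)C(F)(F)F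
Why: Silyl triflate and amine silylate the tertiary alcohol and enolise the enone at its alpha-prime CH2 (soft enolisation) to the cross-conjugated 2-silyloxydiene, the Z enol ether being favoured because it avoids allylic 1,3-strain between the quaternary C4 and C7, while the Weinreb amide is not enolised.

Step 11
Reactants: 18
Product: 19 (6R,7Z,9E)-1-chloro-3-methyl-6-(propan-2-yl)-6,8-bis[(triethylsilyl)oxy]undeca-7,9-dien-2-one
Conditions: ICH2Cl, MeLi·LiBr, THF, −78 °C; pH 7 buffer
Reagents that add atoms: chloroiodomethane, ClCI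
Why: Weinreb ketone synthesis with chloromethyllithium made in situ by iodine–lithium exchange, in which the chelated tetrahedral adduct blocks a second addition and collapses on neutral work-up, gives the chloromethyl ketone while C6 stays masked as its silyl enol ether.

Step 12
Reactants: 19
Product: 21 (1S,4R,5S,8R)-1,8-dimethyl-4-(propan-2-yl)-4,6-bis[(triethylsilyl)oxy]bicyclo[5.3.0]dec-6-en-10-one, via oxyallyl cation 20 (not isolated)
Conditions: iPr2NEt (3 equiv), LiClO4 (3 M in Et2O), 0.02 M, 0 °C to rt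
Reagents that add atoms: none
Why: The amine, helped by lithium coordination, enolises the ketone at C1 (both epimers converge) and the allylic chloride ionises from that enolate to the oxyallyl cation 20 over C1–C10–C9, which is trapped by the tethered 2-silyloxydiene, probably stepwise with C1–C5 formed first at the nucleophilic enol-ether carbon and C9–C8 second. This is the intramolecular (4+3) cycloaddition of oxyallyl cations generated from alpha-halo ketones with base in an ionising medium, known for tethered dienes that give fused five-seven ring systems. The five-membered ring closes by C1–C5 bonding through the C2–C4 tether (5-exo with respect to C5=C6) and the seven-membered ring by union of the enolate carbon C9 with the siloxyallyl terminus C8, so the three-carbon and four-carbon components are joined at both ends. C5 is controlled by C4: with C3 held perpendicular to the diene, allylic 1,3-strain against the C6 silyloxy group places the C4 silyloxy group inside and the isopropyl group outside, so C1 adds to the face that leaves C4–O cis to C6; C1 follows from the extended transition state in which its methyl is anti to H5 (trans fusion), and C8 follows from suprafacial use of the 9E diene. The step needs ionisation to beat direct substitution at CH2Cl (hence the hindered amine), carbon closure onto C8 in preference to oxygen closure or closure onto C6, and survival of the silyl enol ether (hence the aprotic salt medium).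

Step 13
Reactants: 21
Product: 22 (1S,4R,5R,8S)-4-hydroxy-1,8-dimethyl-4-(propan-2-yl)bicyclo[5.3.0]decane-6,10-dione
Conditions: HF·pyridine, pyridine, THF, 0 °C
Reagents that add atoms: none
Why: Buffered fluoride desilylation cleaves the tertiary silyl ether and the silyl enol ether (protonation at C7), freeing the C4 alcohol and the C6 ketone without base that could open the aldol unit or epimerise C5.

Step 14
Reactants: 22
Product: 23 (1S,4R,5S,6S,8S)-4,6-dihydroxy-1,8-dimethyl-4-(propan-2-yl)bicyclo[5.3.0]decan-10-one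
Conditions: Me4NBH(OAc)3, MeCN–AcOH (1:1), −20 to 0 °C
Reagents that add atoms: none
Why: Evans–Saksena reduction, in which the C4 hydroxyl binds boron and hydride is delivered intramolecularly to the C6 carbonyl from the face on which C4–O lies (anti to H5), should give the 4,6-anti diol with C6–O cis to H5, and the C10 ketone, which has no hydroxyl within reach, is not reduced by this mild reagent.

Step 15
Reactants: 23; 24 angelic acid
Product: 26 (1S,4R,5S,6S,8S)-4-hydroxy-1,8-dimethyl-10-oxo-4-(propan-2-yl)bicyclo[5.3.0]decan-6-yl (2Z)-2-methylbut-2-enoate, via mixed anhydride 25 (not isolated)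
Conditions: 24, 2,4,6-Cl3C6H2COCl, Et3N, PhMe, rt; then 23, 80 °C
Reagents that add atoms: none
Why: Yamaguchi-type esterification through the trichlorobenzoic mixed anhydride without a nucleophilic catalyst acylates the secondary C6 hydroxyl with retention and without Z to E isomerisation of the angeloyl group, the tertiary C4 hydroxyl being too hindered to react.

Step 16
Reactants: 26
Product: 27 (1S,4R,5S,6S)-4-hydroxy-1,8-dimethyl-10-oxo-4-(propan-2-yl)bicyclo[5.3.0]dec-8-en-6-yl (2Z)-2-methylbut-2-enoate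
Conditions: 2-iodoxybenzoic acid (IBX, 2 equiv), DMSO–PhF (1:2), 70 °C
Reagents that add atoms: none
Why: IBX dehydrogenation of a ketone to its enone is regiospecific here because C10 can enolise only towards C9 (C1 is quaternary), so C8=C9 forms and the C8 stereocentre is erased, while the tertiary alcohol cannot be oxidised.

Step 17
Reactants: 27
Product: 28 (1S,4R,5S,6S,10S)-4,10-dihydroxy-1,8-dimethyl-4-(propan-2-yl)bicyclo[5.3.0]dec-8-en-6-yl (2Z)-2-methylbut-2-enoate
Conditions: NaBH4, CeCl3·7H2O, MeOH, −40 °C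
Reagents that add atoms: none
Why: Luche 1,2-reduction, in which hydride should enter C10 anti to the axial C1 methyl on the neighbouring quaternary carbon (the open H5 face, as with ketones flanked by an angular methyl), gives the allylic alcohol with C10–OH cis to that methyl, which is the C10 epimer of the target.

Step 18
Reactants: 28; 24 angelic acid
Product: 29 (1S,4R,5S,6S,10R)-4-hydroxy-1,8-dimethyl-4-(propan-2-yl)bicyclo[5.3.0]dec-8-ene-6,10-diyl bis[(2Z)-2-methylbut-2-enoate] (CNP0183261.1)
Conditions: 24, PPh3, DIAD, PhMe, 0 °C to rt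
Reagents that add atoms: none
Why: Mitsunobu esterification, in which the carboxylate displaces the C10 oxyphosphonium with inversion along the same open face the hydride used (no beta-hydrogen is available for elimination), puts the ester trans to the C1 methyl, and because the acid reacts as carboxylate and is never acyl-activated its Z geometry should be kept, the tertiary C4 hydroxyl being inert.

Compound list
1 | prop-2-yn-1-ol | C#CCO | starting material
2 | isopropylmagnesium chloride | CC(C)[Mg]Cl | starting material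
3 | 3-methyl-2-methylidenebutan-1-ol | C=C(CO)C(C)C | intermediate
4 | [(2R)-2-(propan-2-yl)oxiran-2-yl]methanol | OC[C@]1(C(C)C)CO1 | intermediate
5 | (2R)-2-(iodomethyl)-3-methylbutane-1,2-diol | OC[C@@](O)(CI)C(C)C | intermediate
6 | methyl methacrylate | C=C(C)C(=O)OC | starting material
7 | methyl (5R)-5,6-dihydroxy-2-methyl-5-(propan-2-yl)hexanoate (C2 epimers) | COC(=O)C(C)CC[C@](O)(CO)C(C)C | intermediate
8 | methyl (5R)-5-hydroxy-2-methyl-6-[(4-methylbenzenesulfonyl)oxy]-5-(propan-2-yl)hexanoate | COC(=O)C(C)CC[C@](O)(COS(=O)(=O)c1ccc(C)cc1)C(C)C | intermediate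
9 | methyl 2-methyl-4-[(2R)-2-(propan-2-yl)oxiran-2-yl]butanoate | COC(=O)C(C)CC[C@@]1(C(C)C)CO1 | intermediate
10 | (E)-but-2-enal | C/C=C/C=O | starting material
11 | propane-1,3-dithiol | SCCCS | starting material
12 | 2-[(1E)-prop-1-en-1-yl]-1,3-dithiane | C/C=C/C1SCCCS1 | intermediate
13 | lithium 2-methyl-4-[(2R)-2-(propan-2-yl)oxiran-2-yl]butanoate | [Li+].[O-]C(=O)C(C)CC[C@@]1(C(C)C)CO1 | intermediate
14 | 2-lithio-2-[(1E)-prop-1-en-1-yl]-1,3-dithiane | [Li]C1(/C=C/C)SCCCS1 | intermediate
15 | (5S)-5-hydroxy-2-methyl-5-(propan-2-yl)-6-{2-[(1E)-prop-1-en-1-yl]-1,3-dithian-2-yl}hexanoic acid | OC(=O)C(C)CC[C@@](O)(C(C)C)CC1(/C=C/C)SCCCS1 | intermediate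
16 | (5S)-5-hydroxy-N-methoxy-N,2-dimethyl-5-(propan-2-yl)-6-{2-[(1E)-prop-1-en-1-yl]-1,3-dithian-2-yl}hexanamide | CON(C)C(=O)C(C)CC[C@@](O)(C(C)C)CC1(/C=C/C)SCCCS1 | intermediate
17 | (5S,8E)-5-hydroxy-N-methoxy-N,2-dimethyl-7-oxo-5-(propan-2-yl)dec-8-enamide | CON(C)C(=O)C(C)CC[C@@](O)(C(C)C)CC(=O)/C=C/C | intermediate
18 | (5R,6Z,8E)-N-methoxy-N,2-dimethyl-5-(propan-2-yl)-5,7-bis[(triethylsilyl)oxy]deca-6,8-dienamide | CON(C)C(=O)C(C)CC[C@@](O[Si](CC)(CC)CC)(C(C)C)/C=C(\O[Si](CC)(CC)CC)/C=C/C | intermediate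
19 | (6R,7Z,9E)-1-chloro-3-methyl-6-(propan-2-yl)-6,8-bis[(triethylsilyl)oxy]undeca-7,9-dien-2-one | ClCC(=O)C(C)CC[C@@](O[Si](CC)(CC)CC)(C(C)C)/C=C(\O[Si](CC)(CC)CC)/C=C/C | intermediate
20 | oxyallyl cation (2-oxidoallyl zwitterion over C1–C10–C9) derived from 19 | [CH2+]C([O-])=C(C)CC[C@@](O[Si](CC)(CC)CC)(C(C)C)/C=C(\O[Si](CC)(CC)CC)/C=C/C | intermediate
21 | (1S,4R,5S,8R)-1,8-dimethyl-4-(propan-2-yl)-4,6-bis[(triethylsilyl)oxy]bicyclo[5.3.0]dec-6-en-10-one, trans-fused | CC[Si](CC)(CC)OC1=C[C@H](C)CC(=O)[C@@]2(C)CC[C@@](O[Si](CC)(CC)CC)(C(C)C)[C@H]12 | intermediate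
22 | (1S,4R,5R,8S)-4-hydroxy-1,8-dimethyl-4-(propan-2-yl)bicyclo[5.3.0]decane-6,10-dione | O=C1C[C@H](C)CC(=O)[C@@]2(C)CC[C@@](O)(C(C)C)[C@H]12 | intermediate
23 | (1S,4R,5S,6S,8S)-4,6-dihydroxy-1,8-dimethyl-4-(propan-2-yl)bicyclo[5.3.0]decan-10-one | O[C@H]1C[C@H](C)CC(=O)[C@@]2(C)CC[C@@](O)(C(C)C)[C@H]12 | intermediate
24 | angelic acid, (2Z)-2-methylbut-2-enoic acid | C/C=C(/C)C(=O)O | starting material
25 | (2Z)-2-methylbut-2-enoic 2,4,6-trichlorobenzoic anhydride | C/C=C(/C)C(=O)OC(=O)c1c(Cl)cc(Cl)cc1Cl | intermediate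
26 | (1S,4R,5S,6S,8S)-4-hydroxy-1,8-dimethyl-10-oxo-4-(propan-2-yl)bicyclo[5.3.0]decan-6-yl (2Z)-2-methylbut-2-enoate | C/C=C(/C)C(=O)O[C@H]1C[C@H](C)CC(=O)[C@@]2(C)CC[C@@](O)(C(C)C)[C@H]12 | intermediate
27 | (1S,4R,5S,6S)-4-hydroxy-1,8-dimethyl-10-oxo-4-(propan-2-yl)bicyclo[5.3.0]dec-8-en-6-yl (2Z)-2-methylbut-2-enoate | C/C=C(/C)C(=O)O[C@H]1CC(C)=CC(=O)[C@@]2(C)CC[C@@](O)(C(C)C)[C@H]12 | intermediate
28 | (1S,4R,5S,6S,10S)-4,10-dihydroxy-1,8-dimethyl-4-(propan-2-yl)bicyclo[5.3.0]dec-8-en-6-yl (2Z)-2-methylbut-2-enoate | C/C=C(/C)C(=O)O[C@H]1CC(C)=C[C@H](O)[C@@]2(C)CC[C@@](O)(C(C)C)[C@H]12 | intermediate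
29 | (1S,4R,5S,6S,10R)-4-hydroxy-1,8-dimethyl-4-(propan-2-yl)bicyclo[5.3.0]dec-8-ene-6,10-diyl bis[(2Z)-2-methylbut-2-enoate] | C/C=C(/C)C(=O)O[C@H]1CC(C)=C[C@@H](OC(=O)/C(C)=C\C)[C@@]2(C)CC[C@@](O)(C(C)C)[C@H]12 | target

Total step count: 18. Longest linear sequence: 17 steps (steps 1 to 5 and 7 to 18); step 6 makes the dithiane fragment.

Steps most likely to fail

Step 12. Direct substitution of the primary chloride may outrun the slow enolisation at the hindered C1–H. After C1–C5 bonding the enolate may also close through oxygen or onto C6 to give five-membered (3+2) products, and the ring fusion may form cis. The fallback changes the cation precursor; it sets out from 18 and returns at 21. Dichloromethyllithium (CH2Cl2, LiN(iPr)2, THF, −95 °C) should convert the Weinreb amide into (6R,7Z,9E)-1,1-dichloro-3-methyl-6-(propan-2-yl)-6,8-bis[(triethylsilyl)oxy]undeca-7,9-dien-2-one F1. Its geminal dichloride resists direct substitution and, in the same amine and LiClO4 medium, ionises to a chlorine-stabilised, longer-lived oxyallyl cation. That cation should give (1S,4R,5S,8S)-9-chloro-1,8-dimethyl-4-(propan-2-yl)-4,6-bis[(triethylsilyl)oxy]bicyclo[5.3.0]dec-6-en-10-one F2 as both C9 epimers. Radical dechlorination (Bu3SnH, AIBN, PhH, 80 °C) then leads back to 21.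

Step 18. Displacement at a carbinol carbon flanked by a quaternary centre may be too slow, so that the oxyphosphonium ionises to the C8–C10 allyl cation (loss of configuration, attack at C8) or the alcohol is returned. The sequence also fails if hydride delivery in step 17 is unselective. The fallback delivers oxygen, not hydride, to the open face of C10; it sets out from 23 and returns at 29. Silylation of both hydroxyls (Et3SiOTf, 2,6-lutidine, CH2Cl2, −78 °C) should give (1S,4R,5S,6S,8S)-1,8-dimethyl-4-(propan-2-yl)-4,6-bis[(triethylsilyl)oxy]bicyclo[5.3.0]decan-10-one F3. Enolisation towards C9 and triflation (KN(SiMe3)2, PhNTf2, THF, −78 °C) give the enol triflate (1S,4R,5S,6S,8S)-1,8-dimethyl-4-(propan-2-yl)-4,6-bis[(triethylsilyl)oxy]bicyclo[5.3.0]dec-9-en-10-yl trifluoromethanesulfonate F4. Reduction (Pd(OAc)2, PPh3, Bu3N, HCO2H, DMF, 60 °C) gives the alkene (1R,4R,5S,6S,8S)-1,8-dimethyl-4-(propan-2-yl)-4,6-bis[(triethylsilyl)oxy]bicyclo[5.3.0]dec-9-ene F5. Epoxidation anti to the C1 methyl (mCPBA, NaHCO3, CH2Cl2) should give (1S,4R,5S,6S,8S,9R,10S)-9,10-epoxy-1,8-dimethyl-4-(propan-2-yl)-4,6-bis[(triethylsilyl)oxy]bicyclo[5.3.0]decane F6. Syn elimination with LiNEt2 (Et2O, 0 °C to rt) removes the C8 hydrogen, which lies cis to the epoxide oxygen after a suprafacial cycloaddition. This gives (1S,4R,5S,6S,10R)-1,8-dimethyl-4-(propan-2-yl)-4,6-bis[(triethylsilyl)oxy]bicyclo[5.3.0]dec-8-en-10-ol F7 with C10–O already trans to the methyl. HF·pyridine gives (1S,4R,5S,6S,10R)-1,8-dimethyl-4-(propan-2-yl)bicyclo[5.3.0]dec-8-ene-4,6,10-triol F8. Double esterification of its two secondary hydroxyls with mixed anhydride 25 (PhMe, 80 °C) gives 29.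

Step 7. The allyl-type dithiane anion may alkylate through its remote (gamma) carbon, and opening of an epoxide CH2 beside a quaternary carbon by a tertiary carbanion on a sparingly soluble lithium carboxylate may be too slow. The fallback uses an alkene as carbonyl surrogate; it sets out from 9 and returns at 17. Copper-catalysed opening with CH2=CHMgBr (CuI, THF, −40 °C to rt) and lactonisation of the alkoxide should give (6S)-3-methyl-6-(propan-2-yl)-6-(prop-2-en-1-yl)oxan-2-one F9. Aminolysis (Me3Al, MeNH(OMe)·HCl, CH2Cl2) gives (5S)-5-hydroxy-N-methoxy-N,2-dimethyl-5-(propan-2-yl)oct-7-enamide F10. Ozonolysis (O3, CH2Cl2–MeOH, −78 °C; Me2S) gives (5S)-5-hydroxy-N-methoxy-N,2-dimethyl-7-oxo-5-(propan-2-yl)heptanamide F11. Aldehyde-selective Nozaki–Hiyama–Kishi addition of (E)-1-bromoprop-1-ene (CrCl2, NiCl2 cat., DMF) gives (5S,8E)-5,7-dihydroxy-N-methoxy-N,2-dimethyl-5-(propan-2-yl)dec-8-enamide F12. Oxidation of its allylic alcohol with MnO2 gives 17.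

Further compounds
F1 | step 12 | (6R,7Z,9E)-1,1-dichloro-3-methyl-6-(propan-2-yl)-6,8-bis[(triethylsilyl)oxy]undeca-7,9-dien-2-one | ClC(Cl)C(=O)C(C)CC[C@@](O[Si](CC)(CC)CC)(C(C)C)/C=C(\O[Si](CC)(CC)CC)/C=C/C
F2 | step 12 | (1S,4R,5S,8S)-9-chloro-1,8-dimethyl-4-(propan-2-yl)-4,6-bis[(triethylsilyl)oxy]bicyclo[5.3.0]dec-6-en-10-one (C9 epimers) | CC[Si](CC)(CC)OC1=C[C@H](C)C(Cl)C(=O)[C@@]2(C)CC[C@@](O[Si](CC)(CC)CC)(C(C)C)[C@H]12
F3 | step 18 | (1S,4R,5S,6S,8S)-1,8-dimethyl-4-(propan-2-yl)-4,6-bis[(triethylsilyl)oxy]bicyclo[5.3.0]decan-10-one | CC[Si](CC)(CC)O[C@H]1C[C@H](C)CC(=O)[C@@]2(C)CC[C@@](O[Si](CC)(CC)CC)(C(C)C)[C@H]12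
F4 | step 18 | (1S,4R,5S,6S,8S)-1,8-dimethyl-4-(propan-2-yl)-4,6-bis[(triethylsilyl)oxy]bicyclo[5.3.0]dec-9-en-10-yl trifluoromethanesulfonate | CC[Si](CC)(CC)O[C@H]1C[C@H](C)C=C(OS(=O)(=O)C(F)(F)F)[C@@]2(C)CC[C@@](O[Si](CC)(CC)CC)(C(C)C)[C@H]12
F5 | step 18 | (1R,4R,5S,6S,8S)-1,8-dimethyl-4-(propan-2-yl)-4,6-bis[(triethylsilyl)oxy]bicyclo[5.3.0]dec-9-ene | CC[Si](CC)(CC)O[C@H]1C[C@H](C)C=C[C@@]2(C)CC[C@@](O[Si](CC)(CC)CC)(C(C)C)[C@H]12
F6 | step 18 | (1S,4R,5S,6S,8S,9R,10S)-9,10-epoxy-1,8-dimethyl-4-(propan-2-yl)-4,6-bis[(triethylsilyl)oxy]bicyclo[5.3.0]decane | CC[Si](CC)(CC)O[C@H]1C[C@H](C)[C@H]3O[C@H]3[C@@]2(C)CC[C@@](O[Si](CC)(CC)CC)(C(C)C)[C@H]12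
F7 | step 18 | (1S,4R,5S,6S,10R)-1,8-dimethyl-4-(propan-2-yl)-4,6-bis[(triethylsilyl)oxy]bicyclo[5.3.0]dec-8-en-10-ol | CC[Si](CC)(CC)O[C@H]1CC(C)=C[C@@H](O)[C@@]2(C)CC[C@@](O[Si](CC)(CC)CC)(C(C)C)[C@H]12
F8 | step 18 | (1S,4R,5S,6S,10R)-1,8-dimethyl-4-(propan-2-yl)bicyclo[5.3.0]dec-8-ene-4,6,10-triol | O[C@H]1CC(C)=C[C@@H](O)[C@@]2(C)CC[C@@](O)(C(C)C)[C@H]12
F9 | step 7 | (6S)-3-methyl-6-(propan-2-yl)-6-(prop-2-en-1-yl)oxan-2-one | C=CC[C@]1(C(C)C)CCC(C)C(=O)O1
F10 | step 7 | (5S)-5-hydroxy-N-methoxy-N,2-dimethyl-5-(propan-2-yl)oct-7-enamide | CON(C)C(=O)C(C)CC[C@@](O)(C(C)C)CC=C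
F11 | step 7 | (5S)-5-hydroxy-N-methoxy-N,2-dimethyl-7-oxo-5-(propan-2-yl)heptanamide | CON(C)C(=O)C(C)CC[C@@](O)(C(C)C)CC=O
F12 | step 7 | (5S,8E)-5,7-dihydroxy-N-methoxy-N,2-dimethyl-5-(propan-2-yl)dec-8-enamide (C7 epimers) | CON(C)C(=O)C(C)CC[C@@](O)(C(C)C)CC(O)/C=C/C
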